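**Plan**

- Ring numbering used throughout: C1 (CH–O‑vanilloyl), C2, C3(Me)=C4, C5, C6, C7(Me)=C8, C9 (CH–OH), C10 (CH–iPr).
- Cuts, in retrosynthetic order: the C1–O acyl bond, the ring bond C4–C5, C6–C7 (vinyl onto a C7 iodide), C3–CH3 and C4–Br (methyl‑bromination of a C3≡C4 alkyne), C1–C2 (propargyl onto a C1 aldehyde), C9–C10 (aldol).
- Enabling feature: O1 is homoallylic to the Z C3=C4 alkene and O9 is allylic to the Z C7=C8 alkene, so each cis alkene can be set by its own hydroxyl in open‑chain form. C4–C5 joins the hydrogen‑bearing alkene carbon C4 to a plain CH2, and the two cis alkenes fold the chain so that a C5 borane reaches the C4 halide.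
- Forward order: aldol (C9–C10), propargylation (C1–C2), directed methyl‑bromination (Z C3=C4), vinylation (C6–C7), hydroboration and B‑alkyl Suzuki–Miyaura closure of the only ring (C4–C5), acylation of O1, desilylation. C4 carries bromide so that the C7 iodide can be vinylated selectively after the aluminium chemistry, which a diene would not be expected to survive.
- Stereochemistry: C9 and C10 from the (R)‑benzyloxazolidinone syn‑aldol; C1 from catalyst‑controlled allenylboration; Z C7=C8 from directed trans‑hydroalumination–iodination of but‑2‑yn‑1‑ol; Z C3=C4 from chelation‑driven isomerisation of the alkenylalane.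

Key step: step 10

Remark: (R)‑TRIP is assumed to direct allenyl transfer to the Re face of the aldehyde, as it does with simple aldehydes; if the opposite holds for this substrate, (S)‑TRIP is used.
Remark: with excess 9‑BBN‑H the hindered C1 hydroxyl is assumed to be O‑borylated during hydroboration and freed again by the aqueous base of the coupling.

**Route**

Step 1
Reactants: 1 but‑2‑yn‑1‑ol
Product: 3 (2Z)‑3‑iodobut‑2‑en‑1‑ol, via cyclic alkenylalanate 2 (not isolated)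
Conditions: NaAlH2(OCH2CH2OMe)2 (1.4 equiv), Et2O, 0 °C → rt; then NIS, THF, −78 → 0 °C
Reagents that add atoms: N‑iodosuccinimide, O=C1CCC(=O)N1I
Why: Directed trans‑hydroalumination: the aluminium alkoxide delivers hydride to C2 and closes a five‑membered alkenylalanate with aluminium on C3 cis to the carbinol carbon, and iodinolysis of the C–Al bond with retention fixes the Z‑iodoalkene.

Step 2
Reactants: 3 (2Z)‑3‑iodobut‑2‑en‑1‑ol
Product: 4 (2Z)‑3‑iodobut‑2‑enal
Conditions: MnO2 (activated, excess), CH2Cl2, rt, dark; filtered and used at once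
Reagents that add atoms: none
Why: Manganese dioxide oxidation of an allylic alcohol is neutral and heterogeneous, so the sensitive Z‑iodoenal should form without Z to E isomerisation.

Step 3
Reactants: 5 (4R)‑4‑benzyl‑3‑(3‑methylbutanoyl)‑1,3‑oxazolidin‑2‑one; 4 (2Z)‑3‑iodobut‑2‑enal
Product: 8 (4R)‑4‑benzyl‑3‑[(2R,3R,4Z)‑3‑hydroxy‑5‑iodo‑2‑(propan‑2‑yl)hex‑4‑enoyl]‑1,3‑oxazolidin‑2‑one, via boron enolate 6 (not isolated), via boron aldolate 7 (not isolated)
Conditions: Bu2BOTf (1.2 equiv), Et3N (1.3 equiv), CH2Cl2, −78 → 0 °C; 4, −78 → −10 °C; pH 7 buffer, MeOH, H2O2, 0 °C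
Reagents that add atoms: none
Why: Evans syn‑aldol reaction: the Z(O)‑dibutylboron enolate adds through a closed chair transition state on the enolate face remote from the benzyl group, which sets C10 and C9 syn (2R,3R in the acyl chain) with the absolute sense dictated by the (R)‑auxiliary.

Step 4
Reactants: 8 aldol adduct
Product: 9 (4R)‑4‑benzyl‑3‑[(2R,3R,4Z)‑3‑[(tert‑butyldimethylsilyl)oxy]‑5‑iodo‑2‑(propan‑2‑yl)hex‑4‑enoyl]‑1,3‑oxazolidin‑2‑one
Conditions: TBSOTf, 2,6‑lutidine, CH2Cl2, −78 → 0 °C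
Reagents that add atoms: tert‑butyldimethylsilyl triflate, CC(C)(C)[Si](C)(C)OS(=O)(=O)C(F)(F)F
Why: Silylation of a secondary alcohol with a silyl triflate and a hindered pyridine base is fast at low temperature, which avoids retro‑aldol cleavage of the β‑hydroxy imide.

Step 5
Reactants: 9 silylated imide
Product: 10 (2S,3R,4Z)‑3‑[(tert‑butyldimethylsilyl)oxy]‑5‑iodo‑2‑(propan‑2‑yl)hex‑4‑en‑1‑ol
Conditions: LiBH4, MeOH (1 equiv), THF, 0 °C → rt
Reagents that add atoms: none
Why: Reductive removal of the oxazolidinone with LiBH4 (hydride attack at the exocyclic imide carbonyl) gives the primary alcohol and leaves the silyl ether, the iodoalkene and the C10 stereocentre untouched.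

Step 6
Reactants: 10 primary alcohol
Product: 11 (2R,3R,4Z)‑3‑[(tert‑butyldimethylsilyl)oxy]‑5‑iodo‑2‑(propan‑2‑yl)hex‑4‑enal
Conditions: Dess–Martin periodinane, CH2Cl2, 0 °C → rt
Reagents that add atoms: none
Why: Dess–Martin oxidation is non‑basic and stops at the aldehyde, so the α‑branched aldehyde should form without epimerisation at C10.

Step 7
Reactants: 11 aldehyde
Product: 13 (4R,5S,6R,7Z)‑6‑[(tert‑butyldimethylsilyl)oxy]‑8‑iodo‑5‑(propan‑2‑yl)non‑7‑en‑1‑yn‑4‑ol, via pinacol borate ester 12 (not isolated)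
Conditions: allenylboronic acid pinacol ester (1.5 equiv), (R)‑TRIP [(R)‑3,3′‑bis(2,4,6‑triisopropylphenyl)‑1,1′‑binaphthyl‑2,2′‑diyl hydrogen phosphate] (10 mol%), 4 Å MS, toluene, −20 → 0 °C; aq. NaHCO3
Reagents that add atoms: allenylboronic acid pinacol ester, C=C=CB1OC(C)(C)C(C)(C)O1
Why: Chiral phosphoric acid‑catalysed allenylboration (asymmetric propargylation): the catalyst‑bound boronate adds through a closed six‑membered SE2′ transition state to the Re face of the aldehyde, which sets C1 as R (syn to the C10 isopropyl group) under catalyst control because the intrinsic bias of this α‑branched aldehyde is weak.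

Step 8
Reactants: 13 homopropargylic alcohol
Product: 16 (1Z,4R,5S,6R,7Z)‑1‑bromo‑6‑[(tert‑butyldimethylsilyl)oxy]‑8‑iodo‑2‑methyl‑5‑(propan‑2‑yl)nona‑1,7‑dien‑4‑ol, via E‑alkenylalane 14 (not isolated), via cyclic Z‑alkenylalane 15 (not isolated)
Conditions: AlMe3 (4 equiv), Cp2ZrCl2 (0.3 equiv), (CH2Cl)2, 0 °C → rt; then 80 °C; then NBS, THF, −40 → 0 °C; aq. KNaC4H4O6
Reagents that add atoms: trimethylaluminium, C[Al](C)C; N‑bromosuccinimide, O=C1CCC(=O)N1Br
Why: Negishi carboalumination with chelation‑controlled isomerisation: methyl and aluminium add syn across the terminal alkyne (methyl on C3), heating lets the C1 aluminium alkoxide capture the alkenyl aluminium in a six‑membered Z oxa‑aluminacycle, and bromination of the C–Al bond with retention gives the Z‑bromoalkene.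

Step 9
Reactants: 16 bromo iodo dienol
Product: 17 (1Z,4R,5S,6S,7Z)‑1‑bromo‑6‑[(tert‑butyldimethylsilyl)oxy]‑2,8‑dimethyl‑5‑(propan‑2‑yl)deca‑1,7,9‑trien‑4‑ol
Conditions: tributyl(vinyl)stannane (1.3 equiv), PdCl2(MeCN)2 (5 mol%), DMF, rt, dark
Reagents that add atoms: tributyl(vinyl)stannane, C=C[Sn](CCCC)(CCCC)CCCC
Why: Stille coupling: at room temperature zerovalent palladium inserts into the alkenyl C–I bond far faster than into the alkenyl C–Br bond, and coupling with retention gives the Z diene while the C4 bromide is kept for the ring closure.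

Step 10
Reactants: 17 Z‑bromoalkene Z‑diene
Product: 19 (1R,3Z,7Z,9S,10S)‑9‑[(tert‑butyldimethylsilyl)oxy]‑3,7‑dimethyl‑10‑(propan‑2‑yl)cyclodeca‑3,7‑dien‑1‑ol, via bis‑9‑BBN adduct 18 (not isolated)
Conditions: 9‑BBN‑H (3 equiv), THF, 0 °C → rt; then syringe‑pump addition to PdCl2(dppf)·CH2Cl2 (20 mol%), AsPh3 (20 mol%), Cs2CO3 (4 equiv), degassed DMF/THF/H2O, 50 °C, final 1 mM
Reagents that add atoms: none
Why: 9‑BBN‑H adds anti‑Markovnikov to the monosubstituted C5=C6 end of the diene (boron on C5, hydrogen on C6), zerovalent palladium inserts into the C4–Br bond with retention, the base‑activated C5 borate transmetalates, and reductive elimination forms C4–C5. The closest known reaction type is the intramolecular B‑alkyl Suzuki–Miyaura macrocyclisation, which is well documented for larger rings. The ten‑membered carbocycle closes end‑to‑end at C4–C5 by C(sp3)–C(sp2) reductive elimination from an eleven‑membered alkyl(alkenyl)palladium cycle. No stereocentre is formed: the C1/C10/C9 triad is untouched and both Z alkenes are carried through with retention. The step needs hydroboration at the terminal alkene only, which the bulk of 9‑BBN should secure against the two trisubstituted alkenes and the bromoalkene, and ring closure faster than oligomerisation, which slow addition into a dilute catalyst solution and the chain folding imposed by the two cis alkenes should secure.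

Step 11
Reactants: 20 vanillic acid
Product: 22 4‑[(tert‑butyldimethylsilyl)oxy]‑3‑methoxybenzoic acid, via bis‑silylated vanillate 21 (not isolated)
Conditions: TBSCl (2.5 equiv), imidazole, DMF, rt; then AcOH/THF/H2O, rt
Reagents that add atoms: tert‑butyldimethylsilyl chloride, CC(C)(C)[Si](C)(C)Cl
Why: Exhaustive silylation followed by hydrolysis of the far more labile silyl ester leaves the phenol protected and the carboxylic acid free.

Step 12
Reactants: 19 macrocyclic alcohol; 22 silylated vanillic acid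
Product: 24 (1R,3Z,7Z,9S,10S)‑9‑[(tert‑butyldimethylsilyl)oxy]‑3,7‑dimethyl‑10‑(propan‑2‑yl)cyclodeca‑3,7‑dien‑1‑yl 4‑[(tert‑butyldimethylsilyl)oxy]‑3‑methoxybenzoate, via mixed anhydride 23 (not isolated)
Conditions: 22, 2,4,6‑trichlorobenzoyl chloride, Et3N, THF, rt; then 19, DMAP, toluene, rt → 50 °C
Reagents that add atoms: none
Why: Yamaguchi esterification: DMAP attacks the less hindered vanilloyl carbonyl of the mixed anhydride and the resulting acylpyridinium acylates the hindered C1 alcohol with retention at C1, the C9 oxygen being blocked as its silyl ether.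

Step 13
Reactants: 24 bis‑silylated ester
Product: 25 (1R,3Z,7Z,9S,10R)‑9‑hydroxy‑3,7‑dimethyl‑10‑(propan‑2‑yl)cyclodeca‑3,7‑dien‑1‑yl 4‑hydroxy‑3‑methoxybenzoate (target)
Conditions: HF·pyridine, pyridine, THF, 0 °C → rt
Reagents that add atoms: none
Why: Fluoride cleavage of the aryl and the secondary allylic silyl ether under buffered, non‑basic conditions should free the phenol and the C9 alcohol without a 1,3‑acyl shift from O1 to O9.

**Compound list**

1 | but‑2‑yn‑1‑ol | CC#CCO | starting material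
2 | sodium 2,2‑bis(2‑methoxyethoxy)‑3‑methyl‑2,5‑dihydro‑1,2‑oxaluminol‑2‑uide (cyclic alkenylalanate) | CC1=CCO[Al-]1(OCCOC)OCCOC.[Na+] | intermediate (not isolated)
3 | (2Z)‑3‑iodobut‑2‑en‑1‑ol | OC/C=C(/C)I | intermediate
4 | (2Z)‑3‑iodobut‑2‑enal | O=C/C=C(/C)I | intermediate
5 | (4R)‑4‑benzyl‑3‑(3‑methylbutanoyl)‑1,3‑oxazolidin‑2‑one | CC(C)CC(=O)N1[C@H](Cc2ccccc2)COC1=O | starting material
6 | Z(O)‑dibutylboron enolate of 5 | CC(C)/C=C(\OB(CCCC)CCCC)N1[C@H](Cc2ccccc2)COC1=O | intermediate (not isolated)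
7 | O‑dibutylboryl aldolate of 8 | O=C1OC[C@@H](Cc2ccccc2)N1C(=O)[C@H](C(C)C)[C@@H](OB(CCCC)CCCC)/C=C(C)\I | intermediate (not isolated)
8 | (4R)‑4‑benzyl‑3‑[(2R,3R,4Z)‑3‑hydroxy‑5‑iodo‑2‑(propan‑2‑yl)hex‑4‑enoyl]‑1,3‑oxazolidin‑2‑one | O=C1OC[C@@H](Cc2ccccc2)N1C(=O)[C@H](C(C)C)[C@@H](O)/C=C(C)\I | intermediate
9 | (4R)‑4‑benzyl‑3‑[(2R,3R,4Z)‑3‑[(tert‑butyldimethylsilyl)oxy]‑5‑iodo‑2‑(propan‑2‑yl)hex‑4‑enoyl]‑1,3‑oxazolidin‑2‑one | O=C1OC[C@@H](Cc2ccccc2)N1C(=O)[C@H](C(C)C)[C@@H](O[Si](C)(C)C(C)(C)C)/C=C(C)\I | intermediate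
10 | (2S,3R,4Z)‑3‑[(tert‑butyldimethylsilyl)oxy]‑5‑iodo‑2‑(propan‑2‑yl)hex‑4‑en‑1‑ol | OC[C@H](C(C)C)[C@@H](O[Si](C)(C)C(C)(C)C)/C=C(C)\I | intermediate
11 | (2R,3R,4Z)‑3‑[(tert‑butyldimethylsilyl)oxy]‑5‑iodo‑2‑(propan‑2‑yl)hex‑4‑enal | O=C[C@H](C(C)C)[C@@H](O[Si](C)(C)C(C)(C)C)/C=C(C)\I | intermediate
12 | O‑(pinacolatoboryl) ether of 13 | C#CC[C@@H](OB1OC(C)(C)C(C)(C)O1)[C@H](C(C)C)[C@@H](O[Si](C)(C)C(C)(C)C)/C=C(C)\I | intermediate (not isolated)
13 | (4R,5S,6R,7Z)‑6‑[(tert‑butyldimethylsilyl)oxy]‑8‑iodo‑5‑(propan‑2‑yl)non‑7‑en‑1‑yn‑4‑ol | C#CC[C@@H](O)[C@H](C(C)C)[C@@H](O[Si](C)(C)C(C)(C)C)/C=C(C)\I | intermediate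
14 | E‑alkenyl(dimethyl)alane with O1 as dimethylaluminium alkoxide (Al on C4 trans to C2) | C[Al](C)/C=C(C)/C[C@@H](O[Al](C)C)[C@H](C(C)C)[C@@H](O[Si](C)(C)C(C)(C)C)/C=C(C)\I | intermediate (not isolated)
15 | cyclic Z‑alkenylalane (six‑membered Al–O1–C1–C2–C3=C4 ring, Al‑methyl) | C[Al]1O[C@@H]([C@H](C(C)C)[C@@H](O[Si](C)(C)C(C)(C)C)/C=C(C)\I)CC(C)=C1 | intermediate (not isolated)
16 | (1Z,4R,5S,6R,7Z)‑1‑bromo‑6‑[(tert‑butyldimethylsilyl)oxy]‑8‑iodo‑2‑methyl‑5‑(propan‑2‑yl)nona‑1,7‑dien‑4‑ol | Br/C=C(C)\C[C@@H](O)[C@H](C(C)C)[C@@H](O[Si](C)(C)C(C)(C)C)/C=C(C)\I | intermediate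
17 | (1Z,4R,5S,6S,7Z)‑1‑bromo‑6‑[(tert‑butyldimethylsilyl)oxy]‑2,8‑dimethyl‑5‑(propan‑2‑yl)deca‑1,7,9‑trien‑4‑ol | Br/C=C(C)\C[C@@H](O)[C@H](C(C)C)[C@@H](O[Si](C)(C)C(C)(C)C)/C=C(C)\C=C | intermediate
18 | C5 B‑alkyl‑9‑BBN adduct of 17 with O1 as 9‑BBN borinate | Br/C=C(C)\C[C@@H](OB1C2CCCC1CCC2)[C@H](C(C)C)[C@@H](O[Si](C)(C)C(C)(C)C)/C=C(C)\CCB1C2CCCC1CCC2 | intermediate (not isolated)
19 | (1R,3Z,7Z,9S,10S)‑9‑[(tert‑butyldimethylsilyl)oxy]‑3,7‑dimethyl‑10‑(propan‑2‑yl)cyclodeca‑3,7‑dien‑1‑ol | O[C@@H]1C/C(C)=C\CC/C(C)=C\[C@H](O[Si](C)(C)C(C)(C)C)[C@H]1C(C)C | intermediate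
20 | vanillic acid (4‑hydroxy‑3‑methoxybenzoic acid) | COc1cc(C(=O)O)ccc1O | starting material
21 | tert‑butyldimethylsilyl 4‑[(tert‑butyldimethylsilyl)oxy]‑3‑methoxybenzoate | COc1cc(C(=O)O[Si](C)(C)C(C)(C)C)ccc1O[Si](C)(C)C(C)(C)C | intermediate (not isolated)
22 | 4‑[(tert‑butyldimethylsilyl)oxy]‑3‑methoxybenzoic acid | COc1cc(C(=O)O)ccc1O[Si](C)(C)C(C)(C)C | intermediate
23 | 4‑[(tert‑butyldimethylsilyl)oxy]‑3‑methoxybenzoic 2,4,6‑trichlorobenzoic anhydride | COc1cc(C(=O)OC(=O)c2c(Cl)cc(Cl)cc2Cl)ccc1O[Si](C)(C)C(C)(C)C | intermediate (not isolated)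
24 | (1R,3Z,7Z,9S,10S)‑9‑[(tert‑butyldimethylsilyl)oxy]‑3,7‑dimethyl‑10‑(propan‑2‑yl)cyclodeca‑3,7‑dien‑1‑yl 4‑[(tert‑butyldimethylsilyl)oxy]‑3‑methoxybenzoate | COc1cc(C(=O)O[C@@H]2C/C(C)=C\CC/C(C)=C\[C@H](O[Si](C)(C)C(C)(C)C)[C@H]2C(C)C)ccc1O[Si](C)(C)C(C)(C)C | intermediate
25 | (1R,3Z,7Z,9S,10R)‑9‑hydroxy‑3,7‑dimethyl‑10‑(propan‑2‑yl)cyclodeca‑3,7‑dien‑1‑yl 4‑hydroxy‑3‑methoxybenzoate | COc1cc(C(=O)O[C@@H]2C/C(C)=C\CC/C(C)=C\[C@H](O)[C@H]2C(C)C)ccc1O | target

**Step count**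

Total: 13 steps. Longest linear sequence: 12 steps (steps 1–10, 12 and 13, from but‑2‑yn‑1‑ol); step 11 is a one‑step side branch.

**Steps most likely to fail**

Step 10 (ring closure). Intermolecular coupling may outrun closure of the strained ten‑membered ring and give oligomers, or the alkylborane may be lost by protodeboronation or β‑hydride elimination at the low catalyst concentration that high dilution imposes. The fallback closes the ring by ring‑closing metathesis at C3=C4 instead. It sets out from alcohol 10: alkyl Suzuki–Miyaura coupling of its C7 iodide with potassium but‑3‑enyltrifluoroborate (PdCl2(dppf)·CH2Cl2, Cs2CO3, THF/H2O, 70 °C) should give (2S,3S,4Z)‑3‑[(tert‑butyldimethylsilyl)oxy]‑5‑methyl‑2‑(propan‑2‑yl)nona‑4,8‑dien‑1‑ol F1, which carries C6, C5 and C4 as a butenyl chain. Dess–Martin oxidation should give the aldehyde F2. Allylboration with 2‑methylallylboronic acid pinacol ester under (R)‑TRIP catalysis, as in step 7, should give through the borate ester F3 the homoallylic alcohol F4 with C1 set as R. Metathesis of F4 with second‑generation Grubbs catalyst in dilute toluene at 80 °C should join C3 and C4 with loss of ethene; the cis ring alkene is the less strained isomer in a cyclodecene and is expected to be favoured. The fallback comes back to the route at 19.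

Step 8 (Z‑bromoalkene). The chelation‑driven E to Z isomerisation of the alkenylalane may stay incomplete, and prolonged heating with AlMe3 may damage the allylic silyl ether or erode the regiochemistry of carbometalation. The fallback fixes the Z geometry by a temporary boron tether and sets out from aldehyde 11. Allylboration with 2‑methylallylboronic acid pinacol ester under (R)‑TRIP catalysis should give through the borate ester F5 the alcohol (4R,5S,6R,7Z)‑6‑[(tert‑butyldimethylsilyl)oxy]‑8‑iodo‑2‑methyl‑5‑(propan‑2‑yl)nona‑1,7‑dien‑4‑ol F6. Exchange with vinylboronic acid dibutyl ester (CH2Cl2, rt) should give the mixed vinylboronate F7. Ring‑closing metathesis (second‑generation Grubbs catalyst, CH2Cl2, 40 °C) should then close the six‑membered cyclic alkenylboronate F8, in which the ring holds boron cis to C2. Bromodeboronation with NBS (MeCN, 0 °C), which proceeds with retention, and aqueous work‑up bring the material back to the route at 16.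

Step 7 (C1 carbinol). Facial selection at the hindered α‑branched aldehyde may be poor or may run against the catalyst, since the isopropyl group and the silyloxy‑bearing branch at C10 are of similar size. The fallback secures C1 by inversion instead of by facial control and sets out from aldehyde 11. Whatever the facial outcome of the allenylboration, the C1 epimer (4S,5S,6R,7Z)‑6‑[(tert‑butyldimethylsilyl)oxy]‑8‑iodo‑5‑(propan‑2‑yl)non‑7‑en‑1‑yn‑4‑ol F9 is separated by chromatography. A Mitsunobu reaction (4‑nitrobenzoic acid, PPh3, DIAD, toluene, 0 °C → rt) should convert it with inversion into the (4R)‑configured 4‑nitrobenzoate F10. Methanolysis (K2CO3, MeOH, rt) brings the material back to the route at 13.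

**Further compounds**

F1 | step 10 | (2S,3S,4Z)‑3‑[(tert‑butyldimethylsilyl)oxy]‑5‑methyl‑2‑(propan‑2‑yl)nona‑4,8‑dien‑1‑ol | OC[C@H](C(C)C)[C@@H](O[Si](C)(C)C(C)(C)C)/C=C(C)\CCC=C
F2 | step 10 | (2R,3S,4Z)‑3‑[(tert‑butyldimethylsilyl)oxy]‑5‑methyl‑2‑(propan‑2‑yl)nona‑4,8‑dienal | O=C[C@H](C(C)C)[C@@H](O[Si](C)(C)C(C)(C)C)/C=C(C)\CCC=C
F3 | step 10 | O‑(pinacolatoboryl) ether of F4 | C=C(C)C[C@@H](OB1OC(C)(C)C(C)(C)O1)[C@H](C(C)C)[C@@H](O[Si](C)(C)C(C)(C)C)/C=C(C)\CCC=C
F4 | step 10 | (4R,5S,6S,7Z)‑6‑[(tert‑butyldimethylsilyl)oxy]‑2,8‑dimethyl‑5‑(propan‑2‑yl)dodeca‑1,7,11‑trien‑4‑ol | C=C(C)C[C@@H](O)[C@H](C(C)C)[C@@H](O[Si](C)(C)C(C)(C)C)/C=C(C)\CCC=C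
F5 | step 8 | O‑(pinacolatoboryl) ether of F6 | C=C(C)C[C@@H](OB1OC(C)(C)C(C)(C)O1)[C@H](C(C)C)[C@@H](O[Si](C)(C)C(C)(C)C)/C=C(C)\I
F6 | step 8 | (4R,5S,6R,7Z)‑6‑[(tert‑butyldimethylsilyl)oxy]‑8‑iodo‑2‑methyl‑5‑(propan‑2‑yl)nona‑1,7‑dien‑4‑ol | C=C(C)C[C@@H](O)[C@H](C(C)C)[C@@H](O[Si](C)(C)C(C)(C)C)/C=C(C)\I
F7 | step 8 | butyl ester of the mixed vinylboronate of F6 (O1–B(OBu)–CH=CH2) | C=CB(OCCCC)O[C@H](CC(C)=C)[C@H](C(C)C)[C@@H](O[Si](C)(C)C(C)(C)C)/C=C(C)\I
F8 | step 8 | 2‑butoxy‑4‑methyl‑5,6‑dihydro‑2H‑1,2‑oxaborinine carrying the C10–C7 side chain at ring C6 (cyclic alkenylboronate) | CCCCOB1O[C@@H]([C@H](C(C)C)[C@@H](O[Si](C)(C)C(C)(C)C)/C=C(C)\I)CC(C)=C1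
F9 | step 7 | (4S,5S,6R,7Z)‑6‑[(tert‑butyldimethylsilyl)oxy]‑8‑iodo‑5‑(propan‑2‑yl)non‑7‑en‑1‑yn‑4‑ol | C#CC[C@H](O)[C@H](C(C)C)[C@@H](O[Si](C)(C)C(C)(C)C)/C=C(C)\I
F10 | step 7 | (4R,5S,6R,7Z)‑6‑[(tert‑butyldimethylsilyl)oxy]‑8‑iodo‑5‑(propan‑2‑yl)non‑7‑en‑1‑yn‑4‑yl 4‑nitrobenzoate | O=C(O[C@H](CC#C)[C@H](C(C)C)[C@@H](O[Si](C)(C)C(C)(C)C)/C=C(C)\I)c1ccc(cc1)[N+](=O)[O-]
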